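**Retrosynthetic overview**

1. Remark: the target has no stereocentre and no E/Z element, so it is made as the one achiral compound drawn. Ring A is a fully substituted 5-methoxyresorcinol ring (C1 aroyl, C2/C6 OH, C3/C5 prenyl, C4 OMe); ring B is 3-hydroxyphenyl.
2. Last disconnection: 14 from 13 by O–Si cleavage on ring B. Key disconnection: 13 from aryl iodide 5 and Weinreb amide 8. The ring A C1–C(=O) bond is made by acylation of the C1 aryllithium; in the same operation the two O-bound 1,1-dimethylallyl groups move to C3 and C5 by [3,3] shifts and free both phenols.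
3. Enabling feature: ring A has a mirror plane through C1 and C4, and C1 lies between the two oxygen-bearing carbons C2 and C6. A C1 carbanion is therefore flanked by two ortho oxygens, and once C1 carries the aroyl group each ether oxygen has only one unsubstituted ortho carbon (C3 or C5).
4. 5 comes from 5-methoxyresorcinol (1) by iodination at the carbon between the hydroxyls, double O-alkylation with 3-chloro-3-methylbut-1-yne (3) and semihydrogenation. 8 comes from methyl 3-hydroxybenzoate (6).
5. No ring is formed in the route; both benzene rings are bought.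

Key step: step 6

**Route**

Step 1
Reactants: 1 5-methoxybenzene-1,3-diol (5-methoxyresorcinol)
Product: 2 2-iodo-5-methoxybenzene-1,3-diol
Conditions: I2 (1.0 equiv), NaHCO3, H2O/THF, 0 °C to rt
Reagents that add atoms: iodine, II
Why: Electrophilic aromatic iodination of the resorcinol phenolate in aqueous bicarbonate is expected to go to the carbon between the two hydroxyls, as it does for resorcinol itself, because that carbon is ortho to both phenolate oxygens and para to the methoxy group, and one equivalent of iodine at 0 °C limits over-iodination.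

Step 2
Reactants: 2 2-iodo-5-methoxybenzene-1,3-diol; 3 3-chloro-3-methylbut-1-yne
Product: 4 2-iodo-5-methoxy-1,3-bis[(2-methylbut-3-yn-2-yl)oxy]benzene
Conditions: 3 (2.6 equiv), DBU (3 equiv), CuCl2·2H2O (1 mol%), MeCN, 0 °C
Reagents that add atoms: none
Why: Copper-catalysed O-alkylation of phenols with a tertiary propargylic chloride is the standard entry to aryl 1,1-dimethylpropargyl ethers and runs at 0 °C, far below the temperature at which the aryl iodide or the alkynes would react further.

Step 3
Reactants: 4 2-iodo-5-methoxy-1,3-bis[(2-methylbut-3-yn-2-yl)oxy]benzene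
Product: 5 2-iodo-5-methoxy-1,3-bis[(2-methylbut-3-en-2-yl)oxy]benzene
Conditions: H2 (1 atm), Lindlar catalyst (Pb-poisoned Pd/CaCO3), quinoline, EtOAc, rt, stopped after 2 equiv H2
Reagents that add atoms: none
Why: Lindlar semihydrogenation of a terminal alkyne stops at the alkene, and the poisoned catalyst at room temperature should leave the aryl C–I bond and the tertiary allyl ether C–O bonds untouched.

Step 4
Reactants: 6 methyl 3-hydroxybenzoate
Product: 7 methyl 3-[(tert-butyldimethylsilyl)oxy]benzoate
Conditions: TBSCl, imidazole, DMF, rt
Reagents that add atoms: tert-butyldimethylsilyl chloride, CC(C)(C)[Si](C)(C)Cl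
Why: Imidazole-promoted silylation of an unhindered phenol is routine and masks the ring B hydroxyl against the organometallic reagents of steps 5 and 6.

Step 5
Reactants: 7 methyl 3-[(tert-butyldimethylsilyl)oxy]benzoate
Product: 8 3-[(tert-butyldimethylsilyl)oxy]-N-methoxy-N-methylbenzamide
Conditions: MeNHOMe·HCl (1.5 equiv), i-PrMgCl (3 equiv), THF, −20 °C
Reagents that add atoms: N,O-dimethylhydroxylamine hydrochloride, CNOC.Cl
Why: Aminolysis of a methyl ester by the chloromagnesium amide of N,O-dimethylhydroxylamine gives the Weinreb amide directly at low temperature, where the aryl silyl ether is stable.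

Step 6
Reactants: 5 2-iodo-5-methoxy-1,3-bis[(2-methylbut-3-en-2-yl)oxy]benzene; 8 3-[(tert-butyldimethylsilyl)oxy]-N-methoxy-N-methylbenzamide
Product: 13 {3-[(tert-butyldimethylsilyl)oxy]phenyl}[2,6-dihydroxy-4-methoxy-3,5-bis(3-methylbut-2-en-1-yl)phenyl]methanone, via aryllithium 9 (not isolated), via lithium hemiaminal adduct 10 (not isolated), via diether ketone 11 (not isolated), via monoprenyl phenol 12 (not isolated)
Conditions: t-BuLi (2.0 equiv), THF, −78 °C, 10 min; 8, −78 to −30 °C; AcOH (1.0 equiv), aqueous wash, extraction into PhMe; dried PhMe solution, 110 °C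
Reagents that add atoms: none
Why: Iodine–lithium exchange at the carbon between the two ether-bearing carbons gives aryllithium 9, flanked by two ortho oxygens, which attacks Weinreb amide 8 to form the aryl–carbonyl bond and stops at the N,O-chelated adduct 10; acetic acid then releases ketone 11. On heating, each aryl 1,1-dimethylallyl ether undergoes an aromatic Claisen [3,3] shift through a six-membered chair transition state to a 6-prenylcyclohexa-2,4-dienone that enolises to the phenol, so that O–C cleavage, C-prenyl bond formation and unmasking of the phenol are one event on each side (11 to 12 to 13). The closest known reaction types are the acylation of 2,6-dialkoxyaryllithiums with Weinreb amides and the Claisen rearrangement of aryl 1,1-dimethylallyl ethers used to place prenyl groups ortho to the hydroxyl of acylphenols. No ring is closed and no stereocentre is formed; the allyl inversion inherent to the [3,3] shift turns the tertiary ether terminus into the linear 3-methylbut-2-enyl group. The step needs site selectivity in both stages: the iodine fixes where the carbonyl carbon is attached, and after acylation each ether oxygen has one unsubstituted ortho carbon (C3 or C5), where enolisation, helped by the new O–H···O=C hydrogen bond, should make the shift irreversible, whereas attack at the aroyl-bearing carbon can only revert or leak onward by a Cope shift. Exchange and trapping are run at −78 °C because the aryllithium could otherwise add 5-exo to a flanking vinyl group.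

Step 7
Reactants: 13 {3-[(tert-butyldimethylsilyl)oxy]phenyl}[2,6-dihydroxy-4-methoxy-3,5-bis(3-methylbut-2-en-1-yl)phenyl]methanone
Product: 14 [2,6-dihydroxy-4-methoxy-3,5-bis(3-methylbut-2-en-1-yl)phenyl](3-hydroxyphenyl)methanone
Conditions: TBAF (1.1 equiv), AcOH (1.1 equiv), THF, 0 °C
Reagents that add atoms: none
Why: Fluoride-mediated cleavage of an aryl silyl ether is fast at 0 °C, and the acetic acid buffer keeps the medium near neutral so that the prenyl groups next to free phenols and the methyl ether are not touched.

**Compound list**

1 | 5-methoxybenzene-1,3-diol (5-methoxyresorcinol) | COc1cc(O)cc(O)c1 | starting material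
2 | 2-iodo-5-methoxybenzene-1,3-diol | COc1cc(O)c(I)c(O)c1 | intermediate
3 | 3-chloro-3-methylbut-1-yne | CC(C)(Cl)C#C | starting material
4 | 2-iodo-5-methoxy-1,3-bis[(2-methylbut-3-yn-2-yl)oxy]benzene | COc1cc(OC(C)(C)C#C)c(I)c(OC(C)(C)C#C)c1 | intermediate
5 | 2-iodo-5-methoxy-1,3-bis[(2-methylbut-3-en-2-yl)oxy]benzene | COc1cc(OC(C)(C)C=C)c(I)c(OC(C)(C)C=C)c1 | intermediate
6 | methyl 3-hydroxybenzoate | COC(=O)c1cccc(O)c1 | starting material
7 | methyl 3-[(tert-butyldimethylsilyl)oxy]benzoate | COC(=O)c1cccc(O[Si](C)(C)C(C)(C)C)c1 | intermediate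
8 | 3-[(tert-butyldimethylsilyl)oxy]-N-methoxy-N-methylbenzamide | CON(C)C(=O)c1cccc(O[Si](C)(C)C(C)(C)C)c1 | intermediate
9 | {2,6-bis[(2-methylbut-3-en-2-yl)oxy]-4-methoxyphenyl}lithium | [Li]c1c(OC(C)(C)C=C)cc(OC)cc1OC(C)(C)C=C | intermediate
10 | lithium {2,6-bis[(2-methylbut-3-en-2-yl)oxy]-4-methoxyphenyl}{3-[(tert-butyldimethylsilyl)oxy]phenyl}[methoxy(methyl)amino]methanolate | CON(C)C(O[Li])(c1cccc(O[Si](C)(C)C(C)(C)C)c1)c1c(OC(C)(C)C=C)cc(OC)cc1OC(C)(C)C=C | intermediate
11 | {2,6-bis[(2-methylbut-3-en-2-yl)oxy]-4-methoxyphenyl}{3-[(tert-butyldimethylsilyl)oxy]phenyl}methanone | COc1cc(OC(C)(C)C=C)c(C(=O)c2cccc(O[Si](C)(C)C(C)(C)C)c2)c(OC(C)(C)C=C)c1 | intermediate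
12 | {3-[(tert-butyldimethylsilyl)oxy]phenyl}{2-hydroxy-4-methoxy-3-(3-methylbut-2-en-1-yl)-6-[(2-methylbut-3-en-2-yl)oxy]phenyl}methanone | COc1cc(OC(C)(C)C=C)c(C(=O)c2cccc(O[Si](C)(C)C(C)(C)C)c2)c(O)c1CC=C(C)C | intermediate
13 | {3-[(tert-butyldimethylsilyl)oxy]phenyl}[2,6-dihydroxy-4-methoxy-3,5-bis(3-methylbut-2-en-1-yl)phenyl]methanone | COc1c(CC=C(C)C)c(O)c(C(=O)c2cccc(O[Si](C)(C)C(C)(C)C)c2)c(O)c1CC=C(C)C | intermediate
14 | [2,6-dihydroxy-4-methoxy-3,5-bis(3-methylbut-2-en-1-yl)phenyl](3-hydroxyphenyl)methanone (achiral) | COc1c(CC=C(C)C)c(O)c(C(=O)c2cccc(O)c2)c(O)c1CC=C(C)C | target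

**Step count**

Total steps: 7. Longest linear sequence: 5 steps (steps 1, 2, 3, 6, 7); steps 4 and 5 form the short ring B branch.

**Steps most likely to fail**

Step 6. The hindered aryllithium may be used up before it attacks the amide carbonyl, either by 5-exo carbolithiation onto a flanking vinyl group or by base-induced N–O cleavage of the Weinreb amide. In the thermal stage, part of the first [3,3] shift may also pass through the aroyl-bearing carbon. The fallback replaces acyl substitution by addition to an aldehyde followed by oxidation. It sets out from 5: iodine–lithium exchange as before, then trapping at −78 °C with the much more electrophilic, commercially available 3-[(tert-butyldimethylsilyl)oxy]benzaldehyde should give rac-{2,6-bis[(2-methylbut-3-en-2-yl)oxy]-4-methoxyphenyl}{3-[(tert-butyldimethylsilyl)oxy]phenyl}methanol F1. Oxidation of this carbinol with Dess–Martin periodinane (NaHCO3, CH2Cl2, 0 °C) comes back to the route at ketone 11, which is then heated in toluene as in step 6 to give 13.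

Step 1. Iodination may spread to the two ring carbons next to the methoxy group or run on to di-iodides, because all three free positions are activated. The fallback fixes the site by directed ortho-metalation. It sets out from 1: MOMCl and i-Pr2NEt in CH2Cl2 should give 1-methoxy-3,5-bis(methoxymethoxy)benzene F2. n-BuLi in THF at 0 °C is expected to lithiate between the two methoxymethyl ethers, the more strongly chelating pair, and iodine at −78 °C then gives 2-iodo-5-methoxy-1,3-bis(methoxymethoxy)benzene F3. Brief treatment with HCl in MeOH at rt removes both acetals and comes back to the route at 2.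

Step 3. Hydrogenolysis of the C–I bond on the palladium surface, or over-reduction of the alkenes, may compete with semihydrogenation. The fallback uses stoichiometric hydroboration and protonolysis in place of catalytic hydrogenation. It sets out from 4: dicyclohexylborane (2.2 equiv, THF, 0 °C) should add to both terminal alkynes to give 2-iodo-5-methoxy-1,3-bis{[(3E)-4-(dicyclohexylboranyl)-2-methylbut-3-en-2-yl]oxy}benzene F4. Protonolysis of the two alkenyl–boron bonds with AcOH at rt comes back to the route at 5, and the aryl iodide is inert to both reagents.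

**Further compounds**

F1 | step 6 | rac-{2,6-bis[(2-methylbut-3-en-2-yl)oxy]-4-methoxyphenyl}{3-[(tert-butyldimethylsilyl)oxy]phenyl}methanol | COc1cc(OC(C)(C)C=C)c(C(O)c2cccc(O[Si](C)(C)C(C)(C)C)c2)c(OC(C)(C)C=C)c1
F2 | step 1 | 1-methoxy-3,5-bis(methoxymethoxy)benzene | COCOc1cc(OC)cc(OCOC)c1
F3 | step 1 | 2-iodo-5-methoxy-1,3-bis(methoxymethoxy)benzene | COCOc1cc(OC)cc(OCOC)c1I
F4 | step 3 | 2-iodo-5-methoxy-1,3-bis{[(3E)-4-(dicyclohexylboranyl)-2-methylbut-3-en-2-yl]oxy}benzene | COc1cc(OC(C)(C)/C=C/B(C2CCCCC2)C2CCCCC2)c(I)c(OC(C)(C)/C=C/B(C2CCCCC2)C2CCCCC2)c1
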